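**Plan**

- Feature used: the cyclohexane carries, next to the oxygen-bearing spiro carbon C1, a quaternary carbon C2 (CH3 and the propanoic acid chain) and then a CH, C3, bearing C(CH3)2OH trans to that chain. With C1 as a ketone, C2 and C3 are the α- and β-carbons of 2-methylcyclohex-2-enone.
- Cuts, from the target backwards: CO2H to CH2OH; the tropone C3'–O bond (alkoxide addition–elimination on a 3'-chlorotropone); the C7'(CO2CH3) carbon of the tropone (one-carbon ring expansion of a 4-methoxycyclohexadienone); the aryl–CH2 bond (aryl Grignard reagent plus spiro-epoxide); the C6–CH3 bond; the C3–isopropenyl and C2–allyl bonds (key step).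
- Forward order: the cyclohexane is bought as the enone and receives isopropenyl and allyl in one flask. The side chains are adjusted, C6 is methylated and C1 is turned into a spiro-epoxide. A benzene ring (made in three steps) is attached, expanded to the seven-membered tropone, and the dihydrofuran ring closes last, before the final oxidation.
- Stereochemistry: C3 comes from the chiral copper catalyst and C2 from C3 (allylation anti to isopropenyl). C6 is set by equilibration to the equatorial methyl in the chair locked by the C3 tert-alkyl group. C1 is set by epoxidation anti to the axial C2 methyl and is kept because later steps form only the CH2–aryl and O–C(sp2) bonds.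

Key step: step 1

Remarks on the chemistry:
- Cyclohexane positions are numbered as in ketone 5 throughout (C1 carbonyl/spiro carbon, C2 quaternary carbon, C3 the CH with the three-carbon group, C6 the other α-carbon). Tropone positions are primed (C1' C=O, C2' CH3, C3' Cl or O, C4' CH2 link, C5' H, C6' CH3, C7' CO2CH3).
- TBS = tert-butyldimethylsilyl, TES = triethylsilyl.
- L* = 1-(2,4,6-trimethylphenyl)-3-(1-hydroxy-4-methylpentan-2-yl)-4,5-dihydroimidazolium hexafluorophosphate; the enantiomer is chosen that delivers the alkenyl group to the Si face of C3.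
- Assumption: methyl diazoacetate (24) is bought or freshly prepared as a CH2Cl2 solution and is counted as a starting material; 3-amino-2,6-dimethylphenol (14) is taken as purchasable.

**Route**

Step 1
Reactants: 1 2-methylcyclohex-2-en-1-one; 2 isopropenylmagnesium bromide; 3 allyl iodide
Product: 5 (2R,3R)-2-allyl-2-methyl-3-(prop-1-en-2-yl)cyclohexan-1-one, via magnesium enolate 4 (not isolated)
Conditions: Cu(OTf)2 (3 mol%), L* (4 mol%), Et2O, −30 °C, slow addition of 2; then 3, DMPU, −30 °C → rt
Reagents that add atoms: none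
Why: The Grignard reagent reduces Cu(OTf)2 to monovalent copper, which with the carbene from L* forms a chiral alkenylcopper species that binds the enone, adds oxidatively at the β-carbon (trivalent copper) and reductively eliminates to magnesium enolate 4; allyl iodide then alkylates the enolate carbon. The closest known reaction is the copper–carbene-catalysed asymmetric conjugate addition of Grignard reagents to 2-methylcyclohex-2-enone with alkyl halide trapping of the magnesium enolate. No ring is closed. C3 is set by the ligand (Si-face delivery gives 3R) and C2 by C3, the allyl group entering the tetrasubstituted enolate anti to the isopropenyl group (2R, trans). The step needs 1,4- over 1,2-addition, which copper catalysis and slow Grignard addition should secure, and C- over O-allylation, which the soft iodide and the DMPU-activated enolate should secure.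

Step 2
Reactants: 5 (2R,3R)-2-allyl-2-methyl-3-(prop-1-en-2-yl)cyclohexan-1-one
Product: 7 (2R,3R)-2-(3-hydroxypropyl)-2-methyl-3-(prop-1-en-2-yl)cyclohexan-1-one, via alkylborane 6 (not isolated)
Conditions: Sia2BH (from BH3·SMe2 + 2-methylbut-2-ene), THF, 0 °C; then 3 M NaOH, 30% H2O2, 0 °C → rt
Reagents that add atoms: hydrogen peroxide, OO
Why: Hydroboration–oxidation, in which the bulky dialkylborane should add anti-Markovnikov to the monosubstituted allyl double bond far faster than to the hindered isopropenyl group or the neopentyl-type ketone, and alkaline peroxide turns the C–B bond into the primary alcohol.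

Step 3
Reactants: 7 (2R,3R)-2-(3-hydroxypropyl)-2-methyl-3-(prop-1-en-2-yl)cyclohexan-1-one
Product: 8 (2R,3S)-3-(2-hydroxypropan-2-yl)-2-(3-hydroxypropyl)-2-methylcyclohexan-1-one
Conditions: Co(acac)2 (20 mol%), PhSiH3, O2 (1 atm), THF, rt
Reagents that add atoms: dioxygen, O=O
Why: Mukaiyama hydration, in which hydrogen-atom transfer from a cobalt hydride to the isopropenyl CH2 gives a tertiary radical that is trapped by O2 and reduced to the Markovnikov alcohol without touching ketone or primary alcohol; no stereocentre is formed (the C3 descriptor changes only by priority).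

Step 4
Reactants: 8 (2R,3S)-3-(2-hydroxypropan-2-yl)-2-(3-hydroxypropyl)-2-methylcyclohexan-1-one
Product: 9 (2R,3S)-2-[3-(TBS-oxy)propyl]-3-[2-(TBS-oxy)propan-2-yl]-2-methylcyclohexan-1-one
Conditions: TBSOTf (2.5 equiv), 2,6-lutidine, CH2Cl2, −78 → 0 °C
Reagents that add atoms: tert-butyldimethylsilyl triflate, CC(C)(C)[Si](C)(C)OS(=O)(=O)C(F)(F)F
Why: Silyl ether formation with the triflate, which is reactive enough for the hindered tertiary carbinol, masks both hydroxyls and leaves at C3 a tert-alkyl group that should lock the ring chair.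

Step 5
Reactants: 9 (2R,3S)-2-[3-(TBS-oxy)propyl]-3-[2-(TBS-oxy)propan-2-yl]-2-methylcyclohexan-1-one
Product: 11 (2R,3S,6S)-2-[3-(TBS-oxy)propyl]-3-[2-(TBS-oxy)propan-2-yl]-2,6-dimethylcyclohexan-1-one, via lithium enolate 10 (not isolated)
Conditions: LiN(iPr)2, THF, −78 °C; MeI, −78 → −20 °C; then NaOMe (cat.), MeOH, rt
Reagents that add atoms: iodomethane, CI
Why: Ketone enolate alkylation at the only enolisable α-carbon, followed by base equilibration to the equatorial C6 methyl (6S), since the 6R epimer would hold its methyl syn-axial to the axial C2 methyl in the chair fixed by the equatorial C3 substituent.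

Step 6
Reactants: 11 (2R,3S,6S)-2-[3-(TBS-oxy)propyl]-3-[2-(TBS-oxy)propan-2-yl]-2,6-dimethylcyclohexan-1-one
Product: 12 (2R,3S,6S)-2-[3-(TBS-oxy)propyl]-3-[2-(TBS-oxy)propan-2-yl]-2,6-dimethyl-1-methylidenecyclohexane
Conditions: Ph3PCH3Br, KOtBu, toluene, 100 °C
Reagents that add atoms: methyltriphenylphosphonium bromide, C[P+](c1ccccc1)(c1ccccc1)c1ccccc1.[Br-]
Why: Wittig methylenation under the hot alkoxide/toluene conditions used for hindered ketones, in which the basic medium keeps C6 in its thermodynamically preferred configuration.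

Step 7
Reactants: 12 (2R,3S,6S)-2-[3-(TBS-oxy)propyl]-3-[2-(TBS-oxy)propan-2-yl]-2,6-dimethyl-1-methylidenecyclohexane
Product: 13 (1S,2R,3S,6S)-spiro-epoxide of 12 (oxirane spiro at C1, oxygen cis to the C2 propyl chain and the C6 methyl)
Conditions: mCPBA, NaHCO3, CH2Cl2, 0 °C
Reagents that add atoms: 3-chloroperbenzoic acid, OOC(=O)c1cccc(Cl)c1
Why: Prilezhaev epoxidation of the 1,1-disubstituted alkene, in which the peracid should approach the face anti to the axial C2 methyl so that the oxirane oxygen becomes axial, which is the C1 configuration of the target.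

Step 8
Reactants: 14 3-amino-2,6-dimethylphenol
Product: 16 3-chloro-2,6-dimethylphenol, via diazonium chloride 15 (not isolated)
Conditions: NaNO2, aq. HCl, 0 °C; then CuCl (cat.), aq. HCl, 0 → 60 °C
Reagents that add atoms: hydrochloric acid, Cl
Why: Diazotisation and Sandmeyer chlorination replace the amino group by chlorine, the meta relation of NH2 and OH excluding quinone diazide formation.

Step 9
Reactants: 16 3-chloro-2,6-dimethylphenol
Product: 17 4-bromo-3-chloro-2,6-dimethylphenol
Conditions: Br2, CH2Cl2, 0 °C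
Reagents that add atoms: bromine, BrBr
Why: Electrophilic aromatic bromination directed by the hydroxyl group to its para position, the only activated site left because both ortho positions carry methyl groups.

Step 10
Reactants: 17 4-bromo-3-chloro-2,6-dimethylphenol
Product: 18 (4-bromo-3-chloro-2,6-dimethylphenoxy)(tert-butyl)dimethylsilane
Conditions: TBSCl, imidazole, DMF, rt
Reagents that add atoms: tert-butyldimethylsilyl chloride, CC(C)(C)[Si](C)(C)Cl
Why: Silylation of the phenol so that the aryl bromide can be turned into a Grignard reagent.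

Step 11
Reactants: 18 (4-bromo-3-chloro-2,6-dimethylphenoxy)(tert-butyl)dimethylsilane; 13 (1S,2R,3S,6S)-spiro-epoxide
Product: 20 (1S,2R,3S,6S)-1-{[2-chloro-3,5-dimethyl-4-(TBS-oxy)phenyl]methyl}-2-[3-(TBS-oxy)propyl]-3-[2-(TBS-oxy)propan-2-yl]-2,6-dimethylcyclohexan-1-ol, via aryl Grignard reagent 19 (not isolated)
Conditions: 18, Mg, LiCl, THF, rt; then CuI (10 mol%), 13, THF, −30 °C → rt; H2O
Reagents that add atoms: none
Why: Copper-catalysed SN2 opening of a 2,2-disubstituted epoxide by an aryl Grignard reagent at the CH2 carbon, which leaves the tertiary C–O bond and hence the C1 configuration untouched; the ortho-chloroarylmagnesium species is stable at these temperatures.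

Step 12
Reactants: 20 tertiary alcohol from step 11
Product: 21 triethylsilyl ether of 20 at the C1 oxygen
Conditions: TESOTf, 2,6-lutidine, CH2Cl2, −40 → 0 °C
Reagents that add atoms: triethylsilyl triflate, CC[Si](CC)(CC)OS(=O)(=O)C(F)(F)F
Why: Silylation of the hindered tertiary alcohol with a silyl triflate, so that it cannot add to the dienone or react with the diazo ester in steps 14 and 15.

Step 13
Reactants: 21 triethylsilyl ether
Product: 22 (1S,2R,3S,6S)-1-[(2-chloro-4-hydroxy-3,5-dimethylphenyl)methyl]-1-(TES-oxy)-2-[3-(TBS-oxy)propyl]-3-[2-(TBS-oxy)propan-2-yl]-2,6-dimethylcyclohexane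
Conditions: Cs2CO3 (0.5 equiv), DMF/H2O (10:1), rt
Reagents that add atoms: none
Why: Selective desilylation, since aryl silyl ethers are cleaved by carbonate in wet DMF much faster than alkyl silyl ethers.

Step 14
Reactants: 22 phenol
Product: 23 3-chloro-4-methoxy-2,6-dimethyl-4-{[(1S,2R,3S,6S)-cyclohexyl unit of 22]methyl}cyclohexa-2,5-dien-1-one (both epimers at the methoxy-bearing carbon)
Conditions: PhI(OAc)2, MeOH, 0 °C
Reagents that add atoms: methanol, CO
Why: Oxidative dearomatisation of a para-alkylphenol, in which methanol adds para to the phenoxenium centre to give the 4-methoxycyclohexa-2,5-dienone; the new quaternary carbon is formed unselectively but becomes sp2 again in step 15.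

Step 15
Reactants: 23 4-methoxycyclohexadienone; 24 methyl diazoacetate
Product: 26 methyl 5-chloro-2,6-dimethyl-7-oxo-4-{[(1S,2R,3S,6S)-cyclohexyl unit of 22]methyl}cyclohepta-1,3,5-triene-1-carboxylate, via β-keto ester 25 (not isolated)
Conditions: BF3·OEt2, CH2Cl2, −78 → −20 °C; then Et3N, 0 °C
Reagents that add atoms: none
Why: Proposed new method: the diazo carbon adds to the BF3-activated dienone carbonyl, the diazonium betaine loses N2 with 1,2-shift of the unhalogenated vinyl carbon C6' (the other vinyl carbon is deactivated by its β-chlorine, as vinyl chlorides are toward electrophiles) to give β-keto ester 25, whose enol is a 7-methoxycycloheptatriene that ionises to a hydroxytropylium ion and gives the tropone on base treatment; the closest known reactions are the Büchner–Curtius–Schlotterbeck ring expansion of 4-methoxycyclohexa-2,5-dienones to tropones with trimethylsilyldiazomethane and the BF3- or Et3OBF4-promoted homologation of cycloalkanones to β-keto esters with diazoacetates.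

Step 16
Reactants: 26 chlorotropone ester
Product: 28 methyl ester-tropone spiro ether with free alcohols (the target carrying CH2CH2CH2OH in place of CH2CH2CO2H), via desilylated chlorotropone triol 27 (not isolated)
Conditions: Bu4NF, THF, 0 → 50 °C
Reagents that add atoms: none
Why: Fluoride desilylation followed by intramolecular addition–elimination (vinylogous acyl substitution, five-membered ring closure) of the C1 alkoxide at the chlorine-bearing β-carbon C3' of the tropone, with retention at C1 because only the O–C(sp2) bond is formed; ring closure may precede loss of the last silyl group, and addition at C5' is reversible because it has no leaving group.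

Step 17
Reactants: 28 hydroxypropyl spiro tropone
Product: 29 CNP0448476.1
Conditions: TEMPO (cat.), PhI(OAc)2, MeCN/H2O (1:1), rt
Reagents that add atoms: water, O
Why: Oxoammonium (TEMPO/PhI(OAc)2) oxidation in aqueous acetonitrile takes the primary alcohol through the aldehyde hydrate to the carboxylic acid and should leave the tertiary alcohol and the tropone untouched.

**Compound list**

1 | 2-methylcyclohex-2-en-1-one | O=C1CCCC=C1C | starting material
2 | isopropenylmagnesium bromide | CC(=C)[Mg]Br | starting material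
3 | allyl iodide | C=CCI | starting material
4 | bromomagnesium (R)-2-methyl-3-(prop-1-en-2-yl)cyclohex-1-en-1-olate | CC1=C(O[Mg]Br)CCC[C@@H]1C(C)=C | intermediate
5 | (2R,3R)-2-allyl-2-methyl-3-(prop-1-en-2-yl)cyclohexan-1-one | O=C1CCC[C@H](C(C)=C)[C@@]1(C)CC=C | intermediate
6 | (2R,3R)-2-{3-[bis(3-methylbutan-2-yl)boranyl]propyl}-2-methyl-3-(prop-1-en-2-yl)cyclohexan-1-one | O=C1CCC[C@H](C(C)=C)[C@@]1(C)CCCB(C(C)C(C)C)C(C)C(C)C | intermediate
7 | (2R,3R)-2-(3-hydroxypropyl)-2-methyl-3-(prop-1-en-2-yl)cyclohexan-1-one | O=C1CCC[C@H](C(C)=C)[C@@]1(C)CCCO | intermediate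
8 | (2R,3S)-3-(2-hydroxypropan-2-yl)-2-(3-hydroxypropyl)-2-methylcyclohexan-1-one | O=C1CCC[C@H](C(C)(C)O)[C@@]1(C)CCCO | intermediate
9 | (2R,3S)-2-[3-(TBS-oxy)propyl]-3-[2-(TBS-oxy)propan-2-yl]-2-methylcyclohexan-1-one | O=C1CCC[C@H](C(C)(C)O[Si](C)(C)C(C)(C)C)[C@@]1(C)CCCO[Si](C)(C)C(C)(C)C | intermediate
10 | lithium enolate of 9 (C1=C6) | [Li]OC1=CCC[C@H](C(C)(C)O[Si](C)(C)C(C)(C)C)[C@@]1(C)CCCO[Si](C)(C)C(C)(C)C | intermediate
11 | (2R,3S,6S)-2-[3-(TBS-oxy)propyl]-3-[2-(TBS-oxy)propan-2-yl]-2,6-dimethylcyclohexan-1-one | O=C1[C@@H](C)CC[C@H](C(C)(C)O[Si](C)(C)C(C)(C)C)[C@@]1(C)CCCO[Si](C)(C)C(C)(C)C | intermediate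
12 | (2R,3S,6S)-2-[3-(TBS-oxy)propyl]-3-[2-(TBS-oxy)propan-2-yl]-2,6-dimethyl-1-methylidenecyclohexane | C=C1[C@@H](C)CC[C@H](C(C)(C)O[Si](C)(C)C(C)(C)C)[C@@]1(C)CCCO[Si](C)(C)C(C)(C)C | intermediate
13 | (1S,2R,3S,6S)-spiro-epoxide of 12, oxirane oxygen cis to the C2 chain and the C6 methyl | C1O[C@]12[C@@H](C)CC[C@H](C(C)(C)O[Si](C)(C)C(C)(C)C)[C@@]2(C)CCCO[Si](C)(C)C(C)(C)C | intermediate
14 | 3-amino-2,6-dimethylphenol | Cc1ccc(N)c(C)c1O | starting material
15 | 3-hydroxy-2,4-dimethylbenzenediazonium chloride | Cc1ccc([N+]#N)c(C)c1O.[Cl-] | intermediate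
16 | 3-chloro-2,6-dimethylphenol | Cc1ccc(Cl)c(C)c1O | intermediate
17 | 4-bromo-3-chloro-2,6-dimethylphenol | Cc1cc(Br)c(Cl)c(C)c1O | intermediate
18 | (4-bromo-3-chloro-2,6-dimethylphenoxy)(tert-butyl)dimethylsilane | Cc1cc(Br)c(Cl)c(C)c1O[Si](C)(C)C(C)(C)C | intermediate
19 | [2-chloro-3,5-dimethyl-4-(TBS-oxy)phenyl]magnesium bromide | Cc1cc([Mg]Br)c(Cl)c(C)c1O[Si](C)(C)C(C)(C)C | intermediate
20 | (1S,2R,3S,6S)-1-{[2-chloro-3,5-dimethyl-4-(TBS-oxy)phenyl]methyl}-2-[3-(TBS-oxy)propyl]-3-[2-(TBS-oxy)propan-2-yl]-2,6-dimethylcyclohexan-1-ol | O[C@@]1(Cc2cc(C)c(O[Si](C)(C)C(C)(C)C)c(C)c2Cl)[C@@H](C)CC[C@H](C(C)(C)O[Si](C)(C)C(C)(C)C)[C@@]1(C)CCCO[Si](C)(C)C(C)(C)C | intermediate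
21 | C1-O-triethylsilyl ether of 20 | CC[Si](CC)(CC)O[C@@]1(Cc2cc(C)c(O[Si](C)(C)C(C)(C)C)c(C)c2Cl)[C@@H](C)CC[C@H](C(C)(C)O[Si](C)(C)C(C)(C)C)[C@@]1(C)CCCO[Si](C)(C)C(C)(C)C | intermediate
22 | free phenol of 21 (2-chloro-4-hydroxy-3,5-dimethylbenzyl group at C1) | CC[Si](CC)(CC)O[C@@]1(Cc2cc(C)c(O)c(C)c2Cl)[C@@H](C)CC[C@H](C(C)(C)O[Si](C)(C)C(C)(C)C)[C@@]1(C)CCCO[Si](C)(C)C(C)(C)C | intermediate
23 | 3-chloro-4-methoxy-2,6-dimethyl-4-(cyclohexylmethyl unit of 22)cyclohexa-2,5-dien-1-one, epimer mixture at the methoxy carbon | CC[Si](CC)(CC)O[C@@]1(CC2(OC)C=C(C)C(=O)C(C)=C2Cl)[C@@H](C)CC[C@H](C(C)(C)O[Si](C)(C)C(C)(C)C)[C@@]1(C)CCCO[Si](C)(C)C(C)(C)C | intermediate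
24 | methyl diazoacetate | COC(=O)C=[N+]=[N-] | starting material
25 | methyl 5-chloro-4-methoxy-2,6-dimethyl-7-oxo-4-(cyclohexylmethyl unit)cyclohepta-2,5-diene-1-carboxylate, diastereomer mixture | CC[Si](CC)(CC)O[C@@]1(CC2(OC)C=C(C)C(C(=O)OC)C(=O)C(C)=C2Cl)[C@@H](C)CC[C@H](C(C)(C)O[Si](C)(C)C(C)(C)C)[C@@]1(C)CCCO[Si](C)(C)C(C)(C)C | intermediate
26 | methyl 5-chloro-2,6-dimethyl-7-oxo-4-(cyclohexylmethyl unit)cyclohepta-1,3,5-triene-1-carboxylate (3'-chlorotropone) | CC[Si](CC)(CC)O[C@@]1(CC2=CC(C)=C(C(=O)OC)C(=O)C(C)=C2Cl)[C@@H](C)CC[C@H](C(C)(C)O[Si](C)(C)C(C)(C)C)[C@@]1(C)CCCO[Si](C)(C)C(C)(C)C | intermediate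
27 | fully desilylated triol of 26 | O[C@@]1(CC2=CC(C)=C(C(=O)OC)C(=O)C(C)=C2Cl)[C@@H](C)CC[C@H](C(C)(C)O)[C@@]1(C)CCCO | intermediate
28 | spiro dihydrofuro-tropone methyl ester with 3-hydroxypropyl chain at C2 and 2-hydroxypropan-2-yl at C3 (1S,2R,3S,6S) | COC(=O)c1c(C)cc2c(c(C)c1=O)O[C@@]1(C2)[C@@H](C)CC[C@H](C(C)(C)O)[C@@]1(C)CCCO | intermediate
29 | CNP0448476.1: 3-[(1S,2R,3S,6S)-spiro cyclohexane unit]propanoic acid, spiro carbon S, quaternary carbon R, carbinol-bearing CH S, CH(CH3) S | COC(=O)c1c(C)cc2c(c(C)c1=O)O[C@@]1(C2)[C@@H](C)CC[C@H](C(C)(C)O)[C@@]1(C)CCC(=O)O | target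

**Step count and risks**

Total steps: 17 (steps 1–7 for the epoxide, 8–10 for the aryl bromide, 11–17 after the union). Longest linear sequence: 14 (steps 1–7 and 11–17).

Steps most likely to fail:

1. Step 15 (bears the new-method label). The acceptor-substituted diazo compound may not add to the deactivated, cross-conjugated carbonyl, it may add to a C=C bond instead, or the chlorovinyl carbon may migrate in competition and give the regioisomeric tropone. The fallback uses known reactions and makes the insertion regiospecific. Starting from 23, conjugate reduction with LiBH(s-Bu)3 at the unsubstituted β-carbon gives enone F1. Homologation of this more electrophilic ketone with 24 and Et3OBF4 inserts only on the saturated side, where alkyl migrates in preference to vinyl, and gives β-keto ester F2. Selenation (PhSeCl, pyridine) gives selenide F3. Oxidation with H2O2 and syn-elimination give dienone ester F4, which loses methanol with DBU and comes back to the route at 26.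

2. Step 1. The alkenyl Grignard reagent may add with lower enantioselectivity than alkyl reagents, and the fully substituted magnesium enolate may be allylated slowly or with poor trans selectivity. The fallback keeps both bond formations but separates them. Reagent 2 is transmetallated with Me2AlCl to dimethyl(isopropenyl)alane F5 and added to 1 with copper thiophene-2-carboxylate and a chiral phosphoramidite. The resulting aluminium enolate F6 is captured with allyl chloroformate as allyl enol carbonate F7. Palladium-catalysed decarboxylative Tsuji allylation (Pd2(dba)3, the matched enantiomer of t-Bu-PHOX) then delivers the allyl group trans to the isopropenyl group and returns to the route at 5.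

3. Step 11. Attack at the neopentyl-type CH2 of the oxirane may be slow, so that magnesium halide induces Meinwald rearrangement of the epoxide before the C–C bond forms. The fallback makes the aryl–CH2 bond by carbonyl addition. Alkene 12 is dihydroxylated (OsO4, NMO) from the same face as in step 7 to diol F8. The primary alcohol is oxidised (TEMPO, PhI(OAc)2, CH2Cl2) to hydroxy aldehyde F9, and the tertiary alcohol is silylated (TESOTf, 2,6-lutidine) to silyloxy aldehyde F10. Addition of Grignard reagent 19 to this non-enolisable aldehyde gives benzylic alcohol F11. Its xanthate F12 (NaH, CS2, MeI) is reduced with Bu3SnH/AIBN (Barton–McCombie deoxygenation) to 21, where the route is rejoined.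

Further compounds
F1 | step 15 | 3-chloro-4-methoxy-2,6-dimethyl-4-(cyclohexylmethyl unit)cyclohex-2-en-1-one | CC[Si](CC)(CC)O[C@@]1(CC2(OC)CC(C)C(=O)C(C)=C2Cl)[C@@H](C)CC[C@H](C(C)(C)O[Si](C)(C)C(C)(C)C)[C@@]1(C)CCCO[Si](C)(C)C(C)(C)C
F2 | step 15 | methyl 5-chloro-4-methoxy-2,6-dimethyl-7-oxo-4-(cyclohexylmethyl unit)cyclohept-5-ene-1-carboxylate | CC[Si](CC)(CC)O[C@@]1(CC2(OC)CC(C)C(C(=O)OC)C(=O)C(C)=C2Cl)[C@@H](C)CC[C@H](C(C)(C)O[Si](C)(C)C(C)(C)C)[C@@]1(C)CCCO[Si](C)(C)C(C)(C)C
F3 | step 15 | 1-(phenylselanyl) derivative of F2 | CC[Si](CC)(CC)O[C@@]1(CC2(OC)CC(C)C([Se]c3ccccc3)(C(=O)OC)C(=O)C(C)=C2Cl)[C@@H](C)CC[C@H](C(C)(C)O[Si](C)(C)C(C)(C)C)[C@@]1(C)CCCO[Si](C)(C)C(C)(C)C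
F4 | step 15 | methyl 5-chloro-4-methoxy-2,6-dimethyl-7-oxo-4-(cyclohexylmethyl unit)cyclohepta-1,5-diene-1-carboxylate | CC[Si](CC)(CC)O[C@@]1(CC2(OC)CC(C)=C(C(=O)OC)C(=O)C(C)=C2Cl)[C@@H](C)CC[C@H](C(C)(C)O[Si](C)(C)C(C)(C)C)[C@@]1(C)CCCO[Si](C)(C)C(C)(C)C
F5 | step 1 | dimethyl(prop-1-en-2-yl)alane | C[Al](C)C(C)=C
F6 | step 1 | dimethylaluminium (R)-2-methyl-3-(prop-1-en-2-yl)cyclohex-1-en-1-olate | C[Al](C)OC1=C(C)[C@@H](C(C)=C)CCC1
F7 | step 1 | allyl (R)-2-methyl-3-(prop-1-en-2-yl)cyclohex-1-en-1-yl carbonate | C=CCOC(=O)OC1=C(C)[C@@H](C(C)=C)CCC1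
F8 | step 11 | (1S,2R,3S,6S)-1-(hydroxymethyl)-2-[3-(TBS-oxy)propyl]-3-[2-(TBS-oxy)propan-2-yl]-2,6-dimethylcyclohexan-1-ol | OC[C@]1(O)[C@@H](C)CC[C@H](C(C)(C)O[Si](C)(C)C(C)(C)C)[C@@]1(C)CCCO[Si](C)(C)C(C)(C)C
F9 | step 11 | 1-hydroxycyclohexane-1-carbaldehyde from F8 | O=C[C@]1(O)[C@@H](C)CC[C@H](C(C)(C)O[Si](C)(C)C(C)(C)C)[C@@]1(C)CCCO[Si](C)(C)C(C)(C)C
F10 | step 11 | 1-(TES-oxy)cyclohexane-1-carbaldehyde from F9 | O=C[C@]1(O[Si](CC)(CC)CC)[C@@H](C)CC[C@H](C(C)(C)O[Si](C)(C)C(C)(C)C)[C@@]1(C)CCCO[Si](C)(C)C(C)(C)C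
F11 | step 11 | aryl(1-TES-oxycyclohexyl)methanol, epimer mixture at the carbinol carbon | CC[Si](CC)(CC)O[C@@]1(C(O)c2cc(C)c(O[Si](C)(C)C(C)(C)C)c(C)c2Cl)[C@@H](C)CC[C@H](C(C)(C)O[Si](C)(C)C(C)(C)C)[C@@]1(C)CCCO[Si](C)(C)C(C)(C)C
F12 | step 11 | O-alkyl S-methyl xanthate of F11 | CC[Si](CC)(CC)O[C@@]1(C(OC(=S)SC)c2cc(C)c(O[Si](C)(C)C(C)(C)C)c(C)c2Cl)[C@@H](C)CC[C@H](C(C)(C)O[Si](C)(C)C(C)(C)C)[C@@]1(C)CCCO[Si](C)(C)C(C)(C)C
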